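I took this flask as a small dissolved portion standing over a large solid charge, and I counted the forms of substrate as fractions of the charge.

    dissolved substrate + reagent → target (k1 = 0.143 /M/s)
    reagent ⇌ dormant form (K2 = 94.2, k2 = 0.00520 /s)
    2 dissolved substrate → side product (k3 = 0.00257 /M/s)
    solid substrate → decomposition product (k4 = 2.15 × 10⁻⁶ /s)
    solid substrate ⇌ dissolved substrate, rate k5*(cs5 - [dissolved substrate]) while solid is left; crystals form when [dissolved substrate] > cs5 (cs5 = 2.1 M, k5 = 6.24 × 10⁻⁴ /s)
    gas ⇌ reagent, rate k6*(csat - [reagent]) (k6 = 1.09 /s, csat = 100 mM)

solid substrate 3.0 M; gas 100 mM (held); time 25 min

* amount of target at 25 min, in percent of the solid substrate charged
* concentration of dissolved substrate in solution at 25 min, in percent of saturation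

- a species is counted by the solid substrate in it: one side product counts as two
- for a step with 2 of a species take k times the square, and two of it per event
- given per volume of solution although it is solid: solid substrate
- at the start none of reagent is dissolved
- at the start none of the solid substrate is in solution
- dissolved substrate means what is dissolved; the solid is not counted in it
- run time (flask): 25 min

First I asked whether reagent could keep up. By 25 min the gas could deliver 5450% of the charge into an empty solution, against 65.5% for dissolution and 26.0% for the forward step to dormant form at full reagent, so I held reagent near 100 mM. That made the loss of dissolved substrate to target pseudo-first-order at 0.0143 /s.

How much then stayed dissolved? That constant was 22.9 times the dissolution coefficient, so dissolved substrate rested at 4.18% of saturation, which is 2.93% of the charge.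

How fast did the charge pass? I called the delivery d the fraction of the charge entering solution per minute while solid remains and the solution rests at that level: 0.0251 /min. Over the run it gave 62.8%, less than the charge, so I expected solid to last. I took target as this large amount less two corrections, the portion still dissolved and the side product's share. The selectivity factor for target over side product came to 31.7, and I reckoned 58.0% target.

The forecast said: “Treat this as two quasi-steady states.” It gave 58.2% (57% to 59.5%) and 4.12% (4% to 4.25%). Its target stood slightly above mine and its saturation slightly below.

The simulation gave 58.3% and 4.12%. At 25.0 min dissolved substrate had a half-life of 0.82 min against reagent, short against the 25 min run, and over the second half target rose by 0.0244 /min, slightly slower than d. With twice the dissolution coefficient, a run gave 94.4%, above the forecast's range. For the neighbour read at 15 min, d gives 37.6% delivered, and the same corrections leave 33.7%; its simulation gave 33.9%.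

The numbers belong to no real substance; no experiment stands behind them.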